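**Plan**

- Numbering (germacranolide): C6 lactone O–CH, C7 ring fusion, C8 CH–OAng, C9 CH–OAc, C10(CH3)=C1 (Z), C2 CH–OH, C3 H2, C4(CH3)=C5 (E), C11–C13 methylene lactone; ring 1 is the γ-lactone, ring 2 the ten-membered carbocycle.
- Feature used: C8 and C9 carry a threo diol and C9 is bonded to the Z alkene carbon C10, so C9 can be a dioxolan-4-yl radical (from a carboxylic acid) and C10 a Z alkenyl iodide; the trans acetonide returns the threo diol.
- Retrosynthesis: the O8 angelate, O9 acetate and C11=C13 are removed first; ring 2 is cut at C9–C10; the lactone C–O and C5–C6 are cut to give fragment A (C6–C9, C11, C12 and one extra carboxyl carbon on C9) and fragment B (C1–C5, C10, C14, C15); A is cut at C6–C7 and C7=C11, B at C2–C3.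
- Forward: A and B are joined at C5–C6 with closure of ring 1, ring 2 closes at C9–C10, then C13, the two esters and the free C2 hydroxyl follow.
- Stereochemistry: C8 from commercial D-threitol acetonide (the reduced acetonide of D-tartaric acid); C7 by anti-selective vinylcopper addition next to C8; C6 by Felkin–Anh addition next to C7; C2 by a chiral phosphoric acid; C9 in the ring closure, anti to C8; E alkene by syn methylalumination, Z alkene by trans hydroalumination–iodination.

Key step: step 12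

Remark: alkoxides, enolates and the boron, magnesium or aluminium alkoxides that exist only until aqueous work-up are treated as salts of the numbered compounds and are not numbered apart.
Remark: the S enantiomer of the phosphoric acid in step 7 is assumed to direct the allenyl group to the Si face of the enal, as expected by analogy with aryl aldehydes; should the sense be opposite, its mirror image is used.

**Route**

Step 1
Reactants: 1 (4R,5R)-2,2-dimethyl-1,3-dioxolane-4,5-dimethanol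
Product: 2 [(4R,5R)-5-(tert-butyldimethylsilyloxymethyl)-2,2-dimethyl-1,3-dioxolan-4-yl]methanol
Conditions: NaH (1.0 equiv), THF, 0 °C; TBSCl (1.0 equiv), 0 °C → rt
Reagents that add atoms: tert-butyldimethylsilyl chloride, CC(C)(C)[Si](C)(C)Cl
Why: O-silylation of the monosodium alkoxide of a C2-symmetric diol, whose two hydroxyls are equivalent, so only one monoether can form and no stereocentre is touched.

Step 2
Reactants: 2 [(4R,5R)-5-(tert-butyldimethylsilyloxymethyl)-2,2-dimethyl-1,3-dioxolan-4-yl]methanol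
Product: 4 methyl (2E)-3-[(4R,5R)-5-(tert-butyldimethylsilyloxymethyl)-2,2-dimethyl-1,3-dioxolan-4-yl]prop-2-enoate, via aldehyde 3 (not isolated)
Conditions: (COCl)2, DMSO, CH2Cl2, −78 °C; Et3N; then Ph3P=CHCO2Me, −78 °C → rt
Reagents that add atoms: methyl (triphenylphosphoranylidene)acetate, COC(=O)C=P(c1ccccc1)(c1ccccc1)c1ccccc1
Why: Swern oxidation followed in the same flask by Wittig olefination with a stabilised ylide avoids handling the hydrate-prone α-alkoxy aldehyde and should give the E enoate (a minor Z isomer is removed by chromatography), while the trans-dioxolane has nothing to gain by epimerising.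

Step 3
Reactants: 4 methyl (2E)-3-[(4R,5R)-5-(tert-butyldimethylsilyloxymethyl)-2,2-dimethyl-1,3-dioxolan-4-yl]prop-2-enoate
Product: 6 methyl (3S)-3-[(4R,5R)-5-(tert-butyldimethylsilyloxymethyl)-2,2-dimethyl-1,3-dioxolan-4-yl]pent-4-enoate, via silyl ketene acetal 5 (not isolated)
Conditions: CH2=CHMgBr (4 equiv), CuI (2 equiv), Me3SiCl, THF, −78 → −40 °C; aq. NH4Cl
Reagents that add atoms: vinylmagnesium bromide, C=C[Mg]Br
Why: silyl chloride-accelerated conjugate addition of a vinyl organocopper reagent to an E γ-alkoxy enoate, in which the allylic C–H eclipses the alkene and the C8–O bond lies antiperiplanar to the incoming copper reagent, so the vinyl group (C5 is added later, this is C6 with its future aldehyde carbon) enters anti to O8 and sets C7 as S.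

Step 4
Reactants: 6 methyl (3S)-3-[(4R,5R)-5-(tert-butyldimethylsilyloxymethyl)-2,2-dimethyl-1,3-dioxolan-4-yl]pent-4-enoate
Product: 8 methyl (3R)-3-[(4R,5R)-5-(tert-butyldimethylsilyloxymethyl)-2,2-dimethyl-1,3-dioxolan-4-yl]-4-oxobutanoate, via ozonide 7 (not isolated)
Conditions: O3, CH2Cl2, −78 °C; PPh3, −78 °C → rt
Reagents that add atoms: ozone, [O-][O+]=O
Why: ozonolysis with reductive work-up turns the vinyl group into the C6 aldehyde, the silyl ether, acetonide and ester being inert to ozone, and the aldehyde is used crude so that C7 does not epimerise (its descriptor changes to R only because the priorities change).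

Step 5
Reactants: 9 but-2-yn-1-ol
Product: 11 (2Z)-3-iodobut-2-en-1-ol, via alkenylaluminate 10 (not isolated)
Conditions: NaAlH2(OCH2CH2OMe)2, THF, 0 °C → rt; I2, −78 → 0 °C
Reagents that add atoms: iodine, II
Why: hydroxyl-directed trans-hydroalumination of a propargylic alcohol places aluminium on C3 in a five-membered alkenylaluminate, and iodinolysis with retention gives the Z alkenyl iodide (future C10 and C14).

Step 6
Reactants: 11 (2Z)-3-iodobut-2-en-1-ol
Product: 12 (2Z)-3-iodobut-2-enal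
Conditions: MnO2, CH2Cl2, rt, dark
Reagents that add atoms: none
Why: allylic oxidation with activated MnO2 stops at the enal under neutral conditions that should not isomerise the Z iodide, and the enal is used at once.

Step 7
Reactants: 12 (2Z)-3-iodobut-2-enal
Product: 13 (4S,5Z)-6-iodohept-5-en-1-yn-4-ol
Conditions: allenylboronic acid pinacol ester, (S)-TRIP [(S)-3,3'-bis(2,4,6-triisopropylphenyl)-1,1'-binaphthyl-2,2'-diyl hydrogen phosphate, 5 mol%], 4 Å MS, toluene, 0 °C
Reagents that add atoms: allenylboronic acid pinacol ester, C=C=CB1OC(C)(C)C(C)(C)O1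
Why: chiral phosphoric acid-catalysed propargylation of an enal by an allenylboronate through a closed six-membered transition state gives the homopropargylic alcohol, and the catalyst directs the Si face of the aldehyde, which sets the carbinol (later C2) as S.

Step 8
Reactants: 13 (4S,5Z)-6-iodohept-5-en-1-yn-4-ol
Product: 14 tert-butyl{[(4S,5Z)-6-iodohept-5-en-1-yn-4-yl]oxy}diphenylsilane
Conditions: TBDPSCl, imidazole, DMF, rt
Reagents that add atoms: tert-butyldiphenylsilyl chloride, CC(C)(C)[Si](Cl)(c1ccccc1)c1ccccc1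
Why: standard silylation of a secondary alcohol, the TBDPS group being chosen because it outlasts both the later removal of the primary TBS ether and the acidic acetonide cleavage.

Step 9
Reactants: 14 tert-butyl{[(4S,5Z)-6-iodohept-5-en-1-yn-4-yl]oxy}diphenylsilane; 8 methyl (3R)-3-[(4R,5R)-5-(tert-butyldimethylsilyloxymethyl)-2,2-dimethyl-1,3-dioxolan-4-yl]-4-oxobutanoate
Product: 17 (4S,5R)-4-[(4R,5R)-5-(tert-butyldimethylsilyloxymethyl)-2,2-dimethyl-1,3-dioxolan-4-yl]-5-[(1E,4S,5Z)-4-(tert-butyldiphenylsilyloxy)-6-iodo-2-methylhepta-1,5-dien-1-yl]oxolan-2-one, via alkenylalane 15 (not isolated), via hydroxy ester 16 (not isolated)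
Conditions: 14 (1.5 equiv), AlMe3, Cp2ZrCl2 (20 mol%), H2O (1 equiv), CH2Cl2, −20 °C; 8, −78 → 0 °C; aq. potassium sodium tartrate; PPTS (cat.), CH2Cl2, rt
Reagents that add atoms: trimethylaluminium, C[Al](C)C
Why: zirconium-catalysed Negishi methylalumination (syn, aluminium on the terminal carbon) gives the E alkenylalane, which adds to the aldehyde in preference to the ester; Felkin–Anh addition anti to the dioxolanyl group on C7 should set C6 as R, and the γ-hydroxy ester closes to the trans lactone (ring 1) under mild acid.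

Step 10
Reactants: 17 (4S,5R)-4-[(4R,5R)-5-(tert-butyldimethylsilyloxymethyl)-2,2-dimethyl-1,3-dioxolan-4-yl]-5-[(1E,4S,5Z)-4-(tert-butyldiphenylsilyloxy)-6-iodo-2-methylhepta-1,5-dien-1-yl]oxolan-2-one
Product: 18 (4S,5R)-4-[(4R,5R)-5-(hydroxymethyl)-2,2-dimethyl-1,3-dioxolan-4-yl]-5-[(1E,4S,5Z)-4-(tert-butyldiphenylsilyloxy)-6-iodo-2-methylhepta-1,5-dien-1-yl]oxolan-2-one
Conditions: HF·pyridine, pyridine, THF, 0 °C
Reagents that add atoms: none
Why: buffered HF·pyridine cleaves a primary TBS ether far faster than the hindered secondary TBDPS ether and leaves the acetonide and the lactone untouched.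

Step 11
Reactants: 18 (4S,5R)-4-[(4R,5R)-5-(hydroxymethyl)-2,2-dimethyl-1,3-dioxolan-4-yl]-5-[(1E,4S,5Z)-4-(tert-butyldiphenylsilyloxy)-6-iodo-2-methylhepta-1,5-dien-1-yl]oxolan-2-one
Product: 20 (4S,5R)-5-{(2R,3S)-2-[(1E,4S,5Z)-4-(tert-butyldiphenylsilyloxy)-6-iodo-2-methylhepta-1,5-dien-1-yl]-5-oxooxolan-3-yl}-2,2-dimethyl-1,3-dioxolane-4-carboxylic acid, via aldehyde 19 (not isolated)
Conditions: TEMPO (20 mol%), PhI(OAc)2 (2.2 equiv), MeCN/H2O (1:1), rt
Reagents that add atoms: water, O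
Why: oxoammonium (TEMPO) oxidation with PhI(OAc)2 in aqueous acetonitrile takes the primary alcohol through the aldehyde hydrate to the acid without touching the alkenes or the alkenyl iodide, and any epimerisation at C9 is harmless because C9 becomes a radical.

Step 12
Reactants: 20 (4S,5R)-5-{(2R,3S)-2-[(1E,4S,5Z)-4-(tert-butyldiphenylsilyloxy)-6-iodo-2-methylhepta-1,5-dien-1-yl]-5-oxooxolan-3-yl}-2,2-dimethyl-1,3-dioxolane-4-carboxylic acid
Product: 21 (2S,6R,7S,8R,9R)-2-(tert-butyldiphenylsilyloxy)-8,9-(isopropylidenedioxy)germacra-1(10)Z,4E-dien-12,6-olide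
Conditions: [Ir(dF(CF3)ppy)2(dtbbpy)]PF6 (2 mol%; dF(CF3)ppy = cyclometalated 2-(2,4-difluorophenyl)-5-(trifluoromethyl)pyridine, dtbbpy = 4,4'-di-tert-butyl-2,2'-bipyridine), NiCl2·DME (20 mol%; DME = 1,2-dimethoxyethane), dtbbpy (25 mol%), Cs2CO3 (2 equiv), degassed DMF (0.002 M), blue LEDs (450 nm), 25 °C
Reagents that add atoms: none
Why: Proposed new method: the excited trivalent iridium photocatalyst oxidises the caesium carboxylate of 20, loss of CO2 leaves a dioxolan-4-yl radical at C9, and the reduced iridium complex returns nickel to the zerovalent state, which inserts into the C10–I bond; the divalent alkenylnickel iodide captures the C9 radical and the trivalent nickel centre so formed eliminates reductively to make C9–C10. The closest known reaction type is the intermolecular nickel–photoredox decarboxylative coupling of α-oxy carboxylic acids with alkenyl halides, and its use to close a ten-membered carbocycle is what is new. Ring 2 closes by C(sp3)–C(sp2) reductive elimination from an eleven-membered nickelacycle, that is by radical capture at the metal and not by exo or endo addition to an alkene. C9 is set by the neighbouring C8 stereocentre: the nearly planar radical bonds anti to the C8 substituent on the dioxolane, which gives the trans (threo) diol whatever the configuration of the acid, while oxidative addition and reductive elimination keep the Z geometry at C10. The step needs ring closure to outrun oligomerisation, hydrogen capture and attack on other π bonds: high dilution serves the first, the lactone carries no methylene group that could accept the radical, and 5-exo addition to C4=C5 is disfavoured because C5 and C8 are trans on the lactone and would have to form a trans-fused bicyclo[3.3.0]octane.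

Step 13
Reactants: 21 (2S,6R,7S,8R,9R)-2-(tert-butyldiphenylsilyloxy)-8,9-(isopropylidenedioxy)germacra-1(10)Z,4E-dien-12,6-olide
Product: 22 11-(dimethylaminomethyl) derivative of 21 (C11 configuration of no consequence)
Conditions: LiN(iPr)2, THF, −78 °C; Me2N=CH2 I (N,N-dimethylmethyleneiminium iodide), −78 °C → rt
Reagents that add atoms: N,N-dimethylmethyleneiminium iodide, C=[N+](C)C.[I-]
Why: kinetic lactone enolate formation and Mannich alkylation with Eschenmoser's salt at C11, the acetonide masking both hydroxyls and no leaving group standing β to the enolate.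

Step 14
Reactants: 22 11-(dimethylaminomethyl) derivative of 21
Product: 24 (2S,6R,7S,8R,9R)-2-(tert-butyldiphenylsilyloxy)-8,9-(isopropylidenedioxy)germacra-1(10)Z,4E,11(13)-trien-12,6-olide, via ammonium iodide 23 (not isolated)
Conditions: MeI, MeOH, rt; then aq. NaHCO3, CH2Cl2, rt
Reagents that add atoms: none
Why: quaternisation of the amine and E1cB-type Hofmann elimination of the β-ammonium lactone deliver the exocyclic C11=C13 methylene under mild base.

Step 15
Reactants: 24 (2S,6R,7S,8R,9R)-2-(tert-butyldiphenylsilyloxy)-8,9-(isopropylidenedioxy)germacra-1(10)Z,4E,11(13)-trien-12,6-olide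
Product: 25 (2S,6R,7R,8R,9R)-2-(tert-butyldiphenylsilyloxy)-8,9-dihydroxygermacra-1(10)Z,4E,11(13)-trien-12,6-olide
Conditions: AcOH/H2O (4:1), 45 °C
Reagents that add atoms: none
Why: acid hydrolysis of the isopropylidene acetal, which the TBDPS ether survives and which the two ring alkenes, deactivated by their allylic oxygens, should pass without transannular reaction.

Step 16
Reactants: 25 (2S,6R,7R,8R,9R)-2-(tert-butyldiphenylsilyloxy)-8,9-dihydroxygermacra-1(10)Z,4E,11(13)-trien-12,6-olide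
Product: 26 (2S,6R,7R,8R,9R)-9-acetoxy-2-(tert-butyldiphenylsilyloxy)-8-hydroxygermacra-1(10)Z,4E,11(13)-trien-12,6-olide
Conditions: AcCl (1.05 equiv), 2,4,6-collidine, CH2Cl2, −78 → −40 °C
Reagents that add atoms: acetyl chloride, CC(=O)Cl
Why: kinetic monoacylation with one equivalent of acetyl chloride and a hindered pyridine base is expected to take the allylic C9 hydroxyl, flanked by the flat C10, before the C8 hydroxyl, which is shielded by the ring-fusion carbon and the lactone.

Step 17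
Reactants: 26 (2S,6R,7R,8R,9R)-9-acetoxy-2-(tert-butyldiphenylsilyloxy)-8-hydroxygermacra-1(10)Z,4E,11(13)-trien-12,6-olide
Product: 27 (2S,6R,7S,8R,9R)-9-acetoxy-8-angeloyloxy-2-(tert-butyldiphenylsilyloxy)germacra-1(10)Z,4E,11(13)-trien-12,6-olide
Conditions: angelic acid, 2,4,6-trichlorobenzoyl chloride, Et3N, toluene, rt; then 26, 75 °C
Reagents that add atoms: angelic acid [(2Z)-2-methylbut-2-enoic acid], C/C=C(/C)C(=O)O
Why: Yamaguchi-type esterification through the mixed 2,4,6-trichlorobenzoic anhydride, run without DMAP, acylates the hindered C8 hydroxyl while keeping the Z geometry of the angelate.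

Step 18
Reactants: 27 (2S,6R,7S,8R,9R)-9-acetoxy-8-angeloyloxy-2-(tert-butyldiphenylsilyloxy)germacra-1(10)Z,4E,11(13)-trien-12,6-olide
Product: 28 (2S,6R,7S,8R,9R)-9-acetoxy-8-angeloyloxy-2-hydroxygermacra-1(10)Z,4E,11(13)-trien-12,6-olide (CNP0316477.1)
Conditions: HF·pyridine, pyridine, THF, 0 °C → rt
Reagents that add atoms: none
Why: fluoride-mediated desilylation under weakly acidic conditions frees the C2 hydroxyl without acyl migration to O2 and without addition to the methylene lactone.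

**Compound list**

1 | (4R,5R)-2,2-dimethyl-1,3-dioxolane-4,5-dimethanol (2,3-O-isopropylidene-D-threitol) | OC[C@H]1OC(C)(C)O[C@@H]1CO | starting material
2 | [(4R,5R)-5-(tert-butyldimethylsilyloxymethyl)-2,2-dimethyl-1,3-dioxolan-4-yl]methanol | CC(C)(C)[Si](C)(C)OC[C@H]1OC(C)(C)O[C@@H]1CO | intermediate
3 | (4S,5R)-5-(tert-butyldimethylsilyloxymethyl)-2,2-dimethyl-1,3-dioxolane-4-carbaldehyde | CC(C)(C)[Si](C)(C)OC[C@H]1OC(C)(C)O[C@@H]1C=O | intermediate
4 | methyl (2E)-3-[(4R,5R)-5-(tert-butyldimethylsilyloxymethyl)-2,2-dimethyl-1,3-dioxolan-4-yl]prop-2-enoate | CC(C)(C)[Si](C)(C)OC[C@H]1OC(C)(C)O[C@@H]1/C=C/C(=O)OC | intermediate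
5 | trimethylsilyl ketene acetal of ester 6 | CC(C)(C)[Si](C)(C)OC[C@H]1OC(C)(C)O[C@@H]1[C@H](C=C)C=C(OC)O[Si](C)(C)C | intermediate
6 | methyl (3S)-3-[(4R,5R)-5-(tert-butyldimethylsilyloxymethyl)-2,2-dimethyl-1,3-dioxolan-4-yl]pent-4-enoate | CC(C)(C)[Si](C)(C)OC[C@H]1OC(C)(C)O[C@@H]1[C@H](C=C)CC(=O)OC | intermediate
7 | 1,2,4-trioxolane (ozonide) of 6 | CC(C)(C)[Si](C)(C)OC[C@H]1OC(C)(C)O[C@@H]1[C@@H](CC(=O)OC)C2OCOO2 | intermediate
8 | methyl (3R)-3-[(4R,5R)-5-(tert-butyldimethylsilyloxymethyl)-2,2-dimethyl-1,3-dioxolan-4-yl]-4-oxobutanoate | CC(C)(C)[Si](C)(C)OC[C@H]1OC(C)(C)O[C@@H]1[C@@H](CC(=O)OC)C=O | intermediate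
9 | but-2-yn-1-ol | CC#CCO | starting material
10 | sodium 2,2-bis(2-methoxyethoxy)-3-methyl-2,5-dihydro-1,2-oxaluminol-2-uide (cyclic alkenylaluminate) | CC1=CCO[Al-]1(OCCOC)OCCOC.[Na+] | intermediate
11 | (2Z)-3-iodobut-2-en-1-ol | OC/C=C(/C)I | intermediate
12 | (2Z)-3-iodobut-2-enal | O=C/C=C(/C)I | intermediate
13 | (4S,5Z)-6-iodohept-5-en-1-yn-4-ol | C#CC[C@H](O)/C=C(/C)I | intermediate
14 | tert-butyl{[(4S,5Z)-6-iodohept-5-en-1-yn-4-yl]oxy}diphenylsilane | C#CC[C@H](O[Si](c1ccccc1)(c2ccccc2)C(C)(C)C)/C=C(/C)I | intermediate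
15 | [(1E,4S,5Z)-4-(tert-butyldiphenylsilyloxy)-6-iodo-2-methylhepta-1,5-dien-1-yl]dimethylalane | C[Al](C)/C=C(\C)C[C@H](O[Si](c1ccccc1)(c2ccccc2)C(C)(C)C)/C=C(/C)I | intermediate
16 | methyl (3S,4R,5E,8S,9Z)-8-(tert-butyldiphenylsilyloxy)-3-[(4R,5R)-5-(tert-butyldimethylsilyloxymethyl)-2,2-dimethyl-1,3-dioxolan-4-yl]-4-hydroxy-10-iodo-6-methylundeca-5,9-dienoate | CC(C)(C)[Si](C)(C)OC[C@H]1OC(C)(C)O[C@@H]1[C@@H](CC(=O)OC)[C@H](O)/C=C(\C)C[C@H](O[Si](c2ccccc2)(c3ccccc3)C(C)(C)C)/C=C(/C)I | intermediate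
17 | (4S,5R)-4-[(4R,5R)-5-(tert-butyldimethylsilyloxymethyl)-2,2-dimethyl-1,3-dioxolan-4-yl]-5-[(1E,4S,5Z)-4-(tert-butyldiphenylsilyloxy)-6-iodo-2-methylhepta-1,5-dien-1-yl]oxolan-2-one | CC(C)(C)[Si](C)(C)OC[C@H]1OC(C)(C)O[C@@H]1[C@H]2CC(=O)O[C@@H]2/C=C(\C)C[C@H](O[Si](c3ccccc3)(c4ccccc4)C(C)(C)C)/C=C(/C)I | intermediate
18 | (4S,5R)-4-[(4R,5R)-5-(hydroxymethyl)-2,2-dimethyl-1,3-dioxolan-4-yl]-5-[(1E,4S,5Z)-4-(tert-butyldiphenylsilyloxy)-6-iodo-2-methylhepta-1,5-dien-1-yl]oxolan-2-one | OC[C@H]1OC(C)(C)O[C@@H]1[C@H]2CC(=O)O[C@@H]2/C=C(\C)C[C@H](O[Si](c3ccccc3)(c4ccccc4)C(C)(C)C)/C=C(/C)I | intermediate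
19 | (4S,5R)-5-{(2R,3S)-2-[(1E,4S,5Z)-4-(tert-butyldiphenylsilyloxy)-6-iodo-2-methylhepta-1,5-dien-1-yl]-5-oxooxolan-3-yl}-2,2-dimethyl-1,3-dioxolane-4-carbaldehyde | O=C[C@H]1OC(C)(C)O[C@@H]1[C@H]2CC(=O)O[C@@H]2/C=C(\C)C[C@H](O[Si](c3ccccc3)(c4ccccc4)C(C)(C)C)/C=C(/C)I | intermediate
20 | (4S,5R)-5-{(2R,3S)-2-[(1E,4S,5Z)-4-(tert-butyldiphenylsilyloxy)-6-iodo-2-methylhepta-1,5-dien-1-yl]-5-oxooxolan-3-yl}-2,2-dimethyl-1,3-dioxolane-4-carboxylic acid | OC(=O)[C@H]1OC(C)(C)O[C@@H]1[C@H]2CC(=O)O[C@@H]2/C=C(\C)C[C@H](O[Si](c3ccccc3)(c4ccccc4)C(C)(C)C)/C=C(/C)I | intermediate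
21 | (2S,6R,7S,8R,9R)-2-(tert-butyldiphenylsilyloxy)-8,9-(isopropylidenedioxy)germacra-1(10)Z,4E-dien-12,6-olide | C1C(=O)O[C@@H]2/C=C(\C)C[C@H](O[Si](c3ccccc3)(c4ccccc4)C(C)(C)C)/C=C(/C)[C@H]5OC(C)(C)O[C@@H]5[C@@H]12 | intermediate
22 | 11-(dimethylaminomethyl) derivative of 21 | CN(C)CC1C(=O)O[C@@H]2/C=C(\C)C[C@H](O[Si](c3ccccc3)(c4ccccc4)C(C)(C)C)/C=C(/C)[C@H]5OC(C)(C)O[C@@H]5[C@@H]12 | intermediate
23 | 11-(trimethylammoniomethyl) iodide of 21 | C[N+](C)(C)CC1C(=O)O[C@@H]2/C=C(\C)C[C@H](O[Si](c3ccccc3)(c4ccccc4)C(C)(C)C)/C=C(/C)[C@H]5OC(C)(C)O[C@@H]5[C@@H]12.[I-] | intermediate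
24 | (2S,6R,7S,8R,9R)-2-(tert-butyldiphenylsilyloxy)-8,9-(isopropylidenedioxy)germacra-1(10)Z,4E,11(13)-trien-12,6-olide | C=C1C(=O)O[C@@H]2/C=C(\C)C[C@H](O[Si](c3ccccc3)(c4ccccc4)C(C)(C)C)/C=C(/C)[C@H]5OC(C)(C)O[C@@H]5[C@@H]12 | intermediate
25 | (2S,6R,7R,8R,9R)-2-(tert-butyldiphenylsilyloxy)-8,9-dihydroxygermacra-1(10)Z,4E,11(13)-trien-12,6-olide | C=C1C(=O)O[C@@H]2/C=C(\C)C[C@H](O[Si](c3ccccc3)(c4ccccc4)C(C)(C)C)/C=C(/C)[C@@H](O)[C@H](O)[C@@H]12 | intermediate
26 | (2S,6R,7R,8R,9R)-9-acetoxy-2-(tert-butyldiphenylsilyloxy)-8-hydroxygermacra-1(10)Z,4E,11(13)-trien-12,6-olide | C=C1C(=O)O[C@@H]2/C=C(\C)C[C@H](O[Si](c3ccccc3)(c4ccccc4)C(C)(C)C)/C=C(/C)[C@@H](OC(C)=O)[C@H](O)[C@@H]12 | intermediate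
27 | (2S,6R,7S,8R,9R)-9-acetoxy-8-angeloyloxy-2-(tert-butyldiphenylsilyloxy)germacra-1(10)Z,4E,11(13)-trien-12,6-olide | C=C1C(=O)O[C@@H]2/C=C(\C)C[C@H](O[Si](c3ccccc3)(c4ccccc4)C(C)(C)C)/C=C(/C)[C@@H](OC(C)=O)[C@H](OC(=O)/C(C)=C\C)[C@@H]12 | intermediate
28 | (2S,6R,7S,8R,9R)-9-acetoxy-8-angeloyloxy-2-hydroxygermacra-1(10)Z,4E,11(13)-trien-12,6-olide (CNP0316477.1) | C=C1C(=O)O[C@@H]2/C=C(\C)C[C@H](O)/C=C(/C)[C@@H](OC(C)=O)[C@H](OC(=O)/C(C)=C\C)[C@@H]12 | target

**Step count and risks**

Total steps: 18. Longest linear sequence: 14 steps (1–4 then 9–18; the branch 5–8 then 9–18 is equally long).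

Most likely to fail:

1. Step 12 (the ring closure). The ring closure may lose to oligomerisation, to hydrogen capture by the C9 radical, to hydrodeiodination, or to ionisation of the allylic lactone by zerovalent nickel. The fallback exchanges the two bond formations, so that C9–C10 is made by the known intermolecular coupling and ring 2 is closed at C5–C6 by a Nozaki–Hiyama–Kishi reaction. It sets out from 6 and 14. HF·pyridine frees the primary alcohol of 6 to give hydroxy ester F1, and TEMPO/PhI(OAc)2 oxidation gives dioxolane carboxylic acid F2. F2 is coupled with alkenyl iodide 14 under the catalysts of step 12 at ordinary concentration (0.05 M) to give enyne ester F3, with the new bond anti to the C8 substituent. Methylalumination of the terminal alkyne (AlMe3, Cp2ZrCl2, H2O, CH2Cl2, −20 °C) and iodinolysis give E alkenyl iodide F4. OsO4 (cat.) with N-methylmorpholine N-oxide, then NaIO4, should cleave only the monosubstituted vinyl group, since one trisubstituted alkene is deactivated by iodine and the other by two allylic C–O bonds; this gives aldehyde F5. CrCl2 with catalytic NiCl2 in DMSO at high dilution closes the ten-membered ring at C5–C6, and the alkoxide lactonises (PPTS if needed), which comes back to the route at 21.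

2. Step 9 (fragment union). Facial selectivity at C6 may be poor, because Felkin–Anh control by the dioxolanyl group and the directing effect of the β-oxygen O8 oppose each other; methyl transfer from aluminium may also compete. The fallback corrects C6 after the addition by an invertive ring closure. It sets out from 8 and 14 as in step 9: the C6-epimeric cis lactone F6 is separated, opened with LiOH in THF/H2O and acidified cold to hydroxy acid F7. Mitsunobu lactonisation (PPh3, diisopropyl azodicarboxylate, toluene, 0 °C) then closes the ring with inversion at C6 and comes back to the route at 17.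

3. Step 16 (monoacetylation). The small acylating agent may not discriminate enough between the two secondary hydroxyls, and the acetyl group may migrate from O9 to O8 during the heated angeloylation. The fallback differentiates the hydroxyls by size with a silyl group instead. It sets out from 25: Et3SiCl and imidazole in CH2Cl2 at −40 °C give the 9-O-triethylsilyl ether F8, and the mixed-anhydride angeloylation of step 17 gives its 8-angelate F9. Brief HF·pyridine/pyridine at 0 °C removes only the triethylsilyl group to give the 9-hydroxy 8-angelate F10, and Ac2O/pyridine with catalytic DMAP at 0 °C comes back to the route at 27.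

**Further compounds**

F1 | step 12 | methyl (3S)-3-[(4R,5R)-5-(hydroxymethyl)-2,2-dimethyl-1,3-dioxolan-4-yl]pent-4-enoate | OC[C@H]1OC(C)(C)O[C@@H]1[C@H](C=C)CC(=O)OC
F2 | step 12 | (4S,5R)-5-[(3S)-5-methoxy-5-oxopent-1-en-3-yl]-2,2-dimethyl-1,3-dioxolane-4-carboxylic acid | OC(=O)[C@H]1OC(C)(C)O[C@@H]1[C@H](C=C)CC(=O)OC
F3 | step 12 | methyl (3S)-3-{(4R,5R)-5-[(2Z,4S)-4-(tert-butyldiphenylsilyloxy)hept-2-en-6-yn-2-yl]-2,2-dimethyl-1,3-dioxolan-4-yl}pent-4-enoate | C#CC[C@H](O[Si](c1ccccc1)(c2ccccc2)C(C)(C)C)/C=C(/C)[C@H]3OC(C)(C)O[C@@H]3[C@H](C=C)CC(=O)OC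
F4 | step 12 | methyl (3S)-3-{(4R,5R)-5-[(2Z,4S,6E)-4-(tert-butyldiphenylsilyloxy)-7-iodo-6-methylhepta-2,6-dien-2-yl]-2,2-dimethyl-1,3-dioxolan-4-yl}pent-4-enoate | I/C=C(\C)C[C@H](O[Si](c1ccccc1)(c2ccccc2)C(C)(C)C)/C=C(/C)[C@H]3OC(C)(C)O[C@@H]3[C@H](C=C)CC(=O)OC
F5 | step 12 | methyl (3R)-3-{(4R,5R)-5-[(2Z,4S,6E)-4-(tert-butyldiphenylsilyloxy)-7-iodo-6-methylhepta-2,6-dien-2-yl]-2,2-dimethyl-1,3-dioxolan-4-yl}-4-oxobutanoate | I/C=C(\C)C[C@H](O[Si](c1ccccc1)(c2ccccc2)C(C)(C)C)/C=C(/C)[C@H]3OC(C)(C)O[C@@H]3[C@@H](CC(=O)OC)C=O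
F6 | step 9 | C6 epimer of 17 (cis lactone, 4S,5S in the oxolanone) | CC(C)(C)[Si](C)(C)OC[C@H]1OC(C)(C)O[C@@H]1[C@H]2CC(=O)O[C@H]2/C=C(\C)C[C@H](O[Si](c3ccccc3)(c4ccccc4)C(C)(C)C)/C=C(/C)I
F7 | step 9 | (3S,4S,5E,8S,9Z)-8-(tert-butyldiphenylsilyloxy)-3-[(4R,5R)-5-(tert-butyldimethylsilyloxymethyl)-2,2-dimethyl-1,3-dioxolan-4-yl]-4-hydroxy-10-iodo-6-methylundeca-5,9-dienoic acid | CC(C)(C)[Si](C)(C)OC[C@H]1OC(C)(C)O[C@@H]1[C@@H](CC(=O)O)[C@@H](O)/C=C(\C)C[C@H](O[Si](c2ccccc2)(c3ccccc3)C(C)(C)C)/C=C(/C)I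
F8 | step 16 | 9-O-triethylsilyl ether of diol 25 | C=C1C(=O)O[C@@H]2/C=C(\C)C[C@H](O[Si](c3ccccc3)(c4ccccc4)C(C)(C)C)/C=C(/C)[C@@H](O[Si](CC)(CC)CC)[C@H](O)[C@@H]12
F9 | step 16 | 8-O-angeloyl 9-O-triethylsilyl derivative of diol 25 | C=C1C(=O)O[C@@H]2/C=C(\C)C[C@H](O[Si](c3ccccc3)(c4ccccc4)C(C)(C)C)/C=C(/C)[C@@H](O[Si](CC)(CC)CC)[C@H](OC(=O)/C(C)=C\C)[C@@H]12
F10 | step 16 | 8-O-angeloyl derivative of diol 25 (9-hydroxyl free) | C=C1C(=O)O[C@@H]2/C=C(\C)C[C@H](O[Si](c3ccccc3)(c4ccccc4)C(C)(C)C)/C=C(/C)[C@@H](O)[C@H](OC(=O)/C(C)=C\C)[C@@H]12
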